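C2 of ring C is an isolated CH between O1 and C3, so it can be the methyl carbon of a methoxy group on C8a of ring A. Cutting C2–C3 therefore leads back to a benzil whose carbonyl next to ring B is C3. In one light-driven operation the key step transfers a hydrogen from that methoxy group to the C3 oxygen and joins C2 to C3, closing ring C as a 3-hydroxyisoflavanone at the correct oxidation level. The precursor is a prenylated 1,2-diketone carrying three phenol pivalates, built by Sonogashira coupling and alkyne oxidation; dehydration and ester removal complete the synthesis.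

Key step: step 10

Remark: 4-iodoresorcinol is taken as a catalogue compound; the 1,2-diketone is unveiled only after all three phenols are pivaloylated, so that no free ortho-hydroxybenzil (which could close to a cyclic hemiketal or quench the excited state) is ever handled.

Step 1
Reactants: 1 2-methylbut-3-en-2-ol
Product: 3 tert-butyl (2-methylbut-3-en-2-yl) carbonate, via lithium 2-methylbut-3-en-2-olate 2 (not isolated)
Conditions: n-BuLi, THF, −78 °C; then Boc2O, −78 °C → rt
Reagents that add atoms: di-tert-butyl dicarbonate, CC(C)(C)OC(=O)OC(=O)OC(C)(C)C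
Why: Acylation of the tertiary lithium alkoxide 2 with Boc2O (mixed carbonate formation) is fast at low temperature and gives the ionisable allylic carbonate needed for the next step.

Step 2
Reactants: 4 3,5-dimethoxyphenol; 3 tert-butyl (2-methylbut-3-en-2-yl) carbonate
Product: 5 1,3-dimethoxy-5-[(2-methylbut-3-en-2-yl)oxy]benzene
Conditions: Pd(PPh3)4 (2 mol%), 4 Å MS, THF, 0 °C → rt
Reagents that add atoms: none
Why: Tsuji–Trost O-allylation: zerovalent palladium ionises the carbonate with loss of CO2, the tert-butoxide formed deprotonates the phenol, and the phenoxide attacks the more substituted terminus of the allyl complex of divalent palladium under kinetic control, giving the tertiary (1,1-dimethylallyl) ether without added base.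

Step 3
Reactants: 5 1,3-dimethoxy-5-[(2-methylbut-3-en-2-yl)oxy]benzene
Product: 7 3,5-dimethoxy-2-(3-methylbut-2-en-1-yl)phenol, via 3,5-dimethoxy-6-prenylcyclohexa-2,4-dien-1-one 6 (not isolated)
Conditions: PhNEt2, 130 °C
Reagents that add atoms: none
Why: Aromatic Claisen rearrangement: the [3,3] shift delivers the allyl unit with inversion to one of the two equivalent ortho carbons as the prenyl group, and the racemic dienone 6 tautomerises at once to the phenol, the basic solvent suppressing acid-catalysed chroman formation.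

Step 4
Reactants: 7 3,5-dimethoxy-2-(3-methylbut-2-en-1-yl)phenol
Product: 9 2-hydroxy-4,6-dimethoxy-3-(3-methylbut-2-en-1-yl)benzaldehyde, via 2-(hydroxymethyl)-3,5-dimethoxy-6-prenylphenol 8 (not isolated)
Conditions: MgCl2, Et3N, (CH2O)n, MeCN, reflux; aq. HCl work-up
Reagents that add atoms: formaldehyde (as paraformaldehyde), C=O
Why: Casnati–Skattebøl ortho-formylation: the magnesium phenoxide delivers formaldehyde through a six-membered chelate to the only free ortho carbon (the ring carbon para to the hydroxyl is not reached), and the magnesium salt of benzylic alcohol 8 is oxidised by a second formaldehyde through Oppenauer-type hydride transfer, all under non-acidic conditions that spare the prenyl group.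

Step 5
Reactants: 9 2-hydroxy-4,6-dimethoxy-3-(3-methylbut-2-en-1-yl)benzaldehyde
Product: 10 2-ethynyl-3,5-dimethoxy-6-(3-methylbut-2-en-1-yl)phenol
Conditions: Bestmann–Ohira reagent, K2CO3, MeOH, rt → 40 °C
Reagents that add atoms: dimethyl (1-diazo-2-oxopropyl)phosphonate, COP(=O)(OC)C(=[N+]=[N-])C(C)=O
Why: Seyferth–Gilbert homologation with the Bestmann–Ohira reagent: methanolysis releases dimethyl (diazomethyl)phosphonate, whose anion adds to the aldehyde and, after Horner–Wadsworth–Emmons-type elimination and loss of N2, a 1,2-hydride shift gives the terminal alkyne, a sequence that tolerates hydroxybenzaldehydes and does not touch the alkene.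

Step 6
Reactants: 10 2-ethynyl-3,5-dimethoxy-6-(3-methylbut-2-en-1-yl)phenol
Product: 11 2-ethynyl-3,5-dimethoxy-6-(3-methylbut-2-en-1-yl)phenyl 2,2-dimethylpropanoate
Conditions: PivCl, Et3N, DMAP (cat.), CH2Cl2, 0 °C → rt
Reagents that add atoms: pivaloyl chloride, CC(C)(C)C(Cl)=O
Why: DMAP-catalysed O-acylation of the unchelated phenol masks O5 before any carbonyl exists next to it, prevents cyclisation of the phenol onto the alkyne, and installs a group with no hydrogen within reach of the future C4 carbonyl.

Step 7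
Reactants: 12 4-iodobenzene-1,3-diol (4-iodoresorcinol)
Product: 13 4-iodo-1,3-phenylene bis(2,2-dimethylpropanoate)
Conditions: PivCl (2.2 equiv), Et3N, DMAP (cat.), CH2Cl2, 0 °C → rt
Reagents that add atoms: pivaloyl chloride, CC(C)(C)C(Cl)=O
Why: Exhaustive DMAP-catalysed O-acylation gives a ring B iodide whose 2′- and 4′-oxygens are masked by groups that carry no abstractable hydrogen and survive palladium catalysis and light.

Step 8
Reactants: 11 2-ethynyl-3,5-dimethoxy-6-(3-methylbut-2-en-1-yl)phenyl 2,2-dimethylpropanoate; 13 4-iodo-1,3-phenylene bis(2,2-dimethylpropanoate)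
Product: 14 4-{[2,4-dimethoxy-6-(pivaloyloxy)-5-(3-methylbut-2-en-1-yl)phenyl]ethynyl}-1,3-phenylene bis(2,2-dimethylpropanoate)
Conditions: PdCl2(PPh3)2 (3 mol%), CuI (5 mol%), Et3N, THF, rt, degassed
Reagents that add atoms: none
Why: Sonogashira coupling: the aryl iodide undergoes oxidative addition at room temperature and couples with the copper acetylide of 11, and because no ortho hydroxyl is free, 5-endo cyclisation to a benzofuran cannot compete.

Step 9
Reactants: 14 4-{[2,4-dimethoxy-6-(pivaloyloxy)-5-(3-methylbut-2-en-1-yl)phenyl]ethynyl}-1,3-phenylene bis(2,2-dimethylpropanoate)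
Product: 15 1-[2,4-dimethoxy-6-(pivaloyloxy)-5-(3-methylbut-2-en-1-yl)phenyl]-2-[2,4-bis(pivaloyloxy)phenyl]ethane-1,2-dione
Conditions: PdCl2 (10 mol%), DMSO, 120 °C
Reagents that add atoms: dimethyl sulfoxide, CS(C)=O
Why: Wacker-type oxidation of a diarylalkyne to a benzil: divalent palladium activates the alkyne toward two successive oxygen transfers from DMSO (released as dimethyl sulfide), while the pivalates are inert and the trisubstituted prenyl alkene, a poor ligand with no free phenol beside it, should be left alone.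

Step 10
Reactants: 15 1-[2,4-dimethoxy-6-(pivaloyloxy)-5-(3-methylbut-2-en-1-yl)phenyl]-2-[2,4-bis(pivaloyloxy)phenyl]ethane-1,2-dione
Product: 17 racemic 3-hydroxy-7-methoxy-5,2′,4′-tris(pivaloyloxy)-6-prenylisoflavanone, via triplet 1,6-biradical 16 (not isolated)
Conditions: hν (blue LEDs, 420–450 nm), degassed benzene (0.005 M), 20 °C
Reagents that add atoms: none
Why: Proposed new method: visible light excites only the n,π* band of the 1,2-diketone, whose triplet should adopt an s-trans dicarbonyl geometry that holds the C3 oxygen beside the twisted ring A, so that this oxygen takes a hydrogen atom from the C8a methoxy group (1,7-transfer through an eight-membered transition state) and leaves the 1,6-biradical 16. The closest known reaction type is the Norrish–Yang photocyclisation of 1-(2-methylphenyl)-1,2-diketones to 2-hydroxyindan-1-ones, supported by the δ-hydrogen abstraction of 2-alkoxyphenyl ketones that leads to 3-hydroxy-2,3-dihydrobenzofurans. Ring C is closed by combination of the C2 aryloxymethyl radical with the C3 ketyl radical after intersystem crossing, a six-membered radical–radical closure that forms the C2–C3 bond. No element in the substrate controls the new C3 stereocentre, which should therefore form as a racemate and is erased in step 11. The step needs abstraction by the C3 oxygen in preference to the C4 oxygen, whose reaction would close a five-membered ring, and this should be secured by the s-trans diketone geometry and by the doubly ortho-substituted C4 carbonyl being twisted out of the plane of ring A. Competing hydrogen donors are absent because O5 and O2′ carry pivalates, the C7 methoxy group and the prenyl CH2 are para and meta to the acyl carbon and out of reach, and the isolated alkene neither absorbs the light nor accepts triplet energy from the diketone.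

Step 11
Reactants: 17 racemic 3-hydroxy-7-methoxy-5,2′,4′-tris(pivaloyloxy)-6-prenylisoflavanone
Product: 19 7-methoxy-5,2′,4′-tris(pivaloyloxy)-6-prenylisoflavone, via C3 chlorosulfite ester 18 (not isolated)
Conditions: SOCl2, pyridine, CH2Cl2, 0 °C → rt
Reagents that add atoms: none
Why: Dehydration of a tertiary α-ketol through its chlorosulfite 18: pyridine-mediated E2 loss of an antiperiplanar C2 hydrogen gives the conjugated γ-pyrone (any tertiary chloride formed by internal return should lose HCl in the same direction, as 3-halochromanones do), which erases the C3 stereocentre and sets the isoflavone oxidation level without an oxidant, the buffered medium sparing alkene and esters.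

Step 12
Reactants: 19 7-methoxy-5,2′,4′-tris(pivaloyloxy)-6-prenylisoflavone
Product: 20 7-O-methylluteone (5,2′,4′-trihydroxy-7-methoxy-6-prenylisoflavone)
Conditions: K2CO3 (3.5 equiv), MeOH–THF, 0 °C → rt; aq. NH4Cl
Reagents that add atoms: none
Why: Carbonate-promoted methanolysis (transesterification) of the three aryl pivalates, which are far more labile than alkyl esters and should cleave under conditions too mild to open the pyrone ring, the weakly acidic quench avoiding acid-catalysed cyclisation of the prenyl group onto the freed O5.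

Compound list
1 | 2-methylbut-3-en-2-ol | CC(C)(O)C=C | starting material
2 | lithium 2-methylbut-3-en-2-olate | [Li+].[O-]C(C)(C)C=C | intermediate
3 | tert-butyl (2-methylbut-3-en-2-yl) carbonate | CC(C)(C)OC(=O)OC(C)(C)C=C | intermediate
4 | 3,5-dimethoxyphenol | COc1cc(O)cc(OC)c1 | starting material
5 | 1,3-dimethoxy-5-[(2-methylbut-3-en-2-yl)oxy]benzene | COc1cc(OC)cc(OC(C)(C)C=C)c1 | intermediate
6 | racemic 3,5-dimethoxy-6-(3-methylbut-2-en-1-yl)cyclohexa-2,4-dien-1-one | O=C1C=C(OC)C=C(OC)C1CC=C(C)C | intermediate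
7 | 3,5-dimethoxy-2-(3-methylbut-2-en-1-yl)phenol | COc1cc(O)c(CC=C(C)C)c(OC)c1 | intermediate
8 | 2-(hydroxymethyl)-3,5-dimethoxy-6-(3-methylbut-2-en-1-yl)phenol (present as its magnesium salt) | COc1cc(OC)c(CO)c(O)c1CC=C(C)C | intermediate
9 | 2-hydroxy-4,6-dimethoxy-3-(3-methylbut-2-en-1-yl)benzaldehyde | COc1cc(OC)c(C=O)c(O)c1CC=C(C)C | intermediate
10 | 2-ethynyl-3,5-dimethoxy-6-(3-methylbut-2-en-1-yl)phenol | COc1cc(OC)c(C#C)c(O)c1CC=C(C)C | intermediate
11 | 2-ethynyl-3,5-dimethoxy-6-(3-methylbut-2-en-1-yl)phenyl 2,2-dimethylpropanoate | COc1cc(OC)c(C#C)c(OC(=O)C(C)(C)C)c1CC=C(C)C | intermediate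
12 | 4-iodobenzene-1,3-diol (4-iodoresorcinol) | Oc1ccc(I)c(O)c1 | starting material
13 | 4-iodo-1,3-phenylene bis(2,2-dimethylpropanoate) | CC(C)(C)C(=O)Oc1ccc(I)c(OC(=O)C(C)(C)C)c1 | intermediate
14 | 4-{[2,4-dimethoxy-6-(pivaloyloxy)-5-(3-methylbut-2-en-1-yl)phenyl]ethynyl}-1,3-phenylene bis(2,2-dimethylpropanoate) | COc1cc(OC)c(C#Cc2ccc(OC(=O)C(C)(C)C)cc2OC(=O)C(C)(C)C)c(OC(=O)C(C)(C)C)c1CC=C(C)C | intermediate
15 | 1-[2,4-dimethoxy-6-(pivaloyloxy)-5-(3-methylbut-2-en-1-yl)phenyl]-2-[2,4-bis(pivaloyloxy)phenyl]ethane-1,2-dione | COc1cc(OC)c(C(=O)C(=O)c2ccc(OC(=O)C(C)(C)C)cc2OC(=O)C(C)(C)C)c(OC(=O)C(C)(C)C)c1CC=C(C)C | intermediate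
16 | triplet 1,6-biradical of 15 (C3 ketyl radical, C2 aryloxymethyl radical on the C8a oxygen) | [CH2]Oc1cc(OC)c(CC=C(C)C)c(OC(=O)C(C)(C)C)c1C(=O)[C](O)c1ccc(OC(=O)C(C)(C)C)cc1OC(=O)C(C)(C)C | intermediate
17 | racemic 3-hydroxy-7-methoxy-5,2′,4′-tris(pivaloyloxy)-6-prenylisoflavanone | COc1cc2OCC(O)(c3ccc(OC(=O)C(C)(C)C)cc3OC(=O)C(C)(C)C)C(=O)c2c(OC(=O)C(C)(C)C)c1CC=C(C)C | intermediate
18 | racemic C3 chlorosulfite ester of 17 | COc1cc2OCC(OS(=O)Cl)(c3ccc(OC(=O)C(C)(C)C)cc3OC(=O)C(C)(C)C)C(=O)c2c(OC(=O)C(C)(C)C)c1CC=C(C)C | intermediate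
19 | 7-methoxy-5,2′,4′-tris(pivaloyloxy)-6-prenylisoflavone | COc1cc2occ(-c3ccc(OC(=O)C(C)(C)C)cc3OC(=O)C(C)(C)C)c(=O)c2c(OC(=O)C(C)(C)C)c1CC=C(C)C | intermediate
20 | 7-O-methylluteone (5,2′,4′-trihydroxy-7-methoxy-6-prenylisoflavone) | COc1cc2occ(-c3ccc(O)cc3O)c(=O)c2c(O)c1CC=C(C)C | target

Total step count: 12. Longest linear sequence: 11 steps (steps 1–6 and 8–12, from 1); step 7 is a one-step side branch.

Steps most likely to fail

1. Step 10 (Proposed new method). The excited diketone may instead transfer hydrogen to the C4 oxygen and close a five-membered ring. It may also decay without reaction through charge transfer from the electron-rich ring A, or the biradical may return the hydrogen without coupling. The fallback uses known chemistry only; it sets out from alkyne 14 and comes back at 19. Gold-catalysed Markovnikov hydration (Ph3PAuNTf2, aqueous dioxane, 80 °C) should place the carbonyl on the alkyne carbon bound to the more electron-rich ring A and give the deoxybenzoin 1-[2,4-dimethoxy-6-(pivaloyloxy)-5-prenylphenyl]-2-[2,4-bis(pivaloyloxy)phenyl]ethan-1-one F1. BCl3 (CH2Cl2, −78 °C) should then cleave only the methyl ether chelated to that ketone, the one on C8a, to give the 2-hydroxydeoxybenzoin 1-[2-hydroxy-4-methoxy-6-(pivaloyloxy)-5-prenylphenyl]-2-[2,4-bis(pivaloyloxy)phenyl]ethan-1-one F2. Condensation of F2 with N,N-dimethylformamide dimethyl acetal, which now supplies C2, and ring closure through the free C8a hydroxyl (the classical deoxybenzoin route to isoflavones) should give 19, from which step 12 follows.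

2. Step 9. Hot divalent palladium may isomerise or oxidise the prenyl alkene, or a neighbouring pivalate carbonyl may add to the activated alkyne and divert it into cyclisation. The fallback sets out from 14 and comes back at 15; both oxygens are brought in through boron and not through a metal-bound oxidant. Pt(PPh3)4-catalysed cis-diboration with B2pin2 (toluene, 90 °C), to which trisubstituted alkenes are inert, should give (Z)-1-[2,4-dimethoxy-6-(pivaloyloxy)-5-prenylphenyl]-2-[2,4-bis(pivaloyloxy)phenyl]-1,2-bis(pinacolboryl)ethene F3. Oxidation of both C–B bonds with anhydrous Me3NO and aqueous work-up should give the racemic benzoin 2-hydroxy-1-[2,4-dimethoxy-6-(pivaloyloxy)-5-prenylphenyl]-2-[2,4-bis(pivaloyloxy)phenyl]ethan-1-one F4, possibly accompanied by the regioisomeric racemic benzoin 2-hydroxy-2-[2,4-dimethoxy-6-(pivaloyloxy)-5-prenylphenyl]-1-[2,4-bis(pivaloyloxy)phenyl]ethan-1-one F5. Dess–Martin periodinane (CH2Cl2, rt) should oxidise either one to 15.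

3. Step 5. Deprotonation of the phenol in basic methanol turns the aldehyde into a vinylogous carboxylate, so addition of the diazophosphonate anion may stall, or the neighbouring phenoxide may intercept the reactive intermediates. The fallback sets out from 9 and comes back at 10. Silylation (TBSOTf, 2,6-lutidine, CH2Cl2) should give the neutral aldehyde 2-[(tert-butyldimethylsilyl)oxy]-4,6-dimethoxy-3-prenylbenzaldehyde F6. Corey–Fuchs homologation then avoids basic methanol altogether: CBr4/PPh3 (CH2Cl2, 0 °C) should give the dibromoalkene tert-butyl[2-(2,2-dibromoethenyl)-3,5-dimethoxy-6-prenylphenoxy]dimethylsilane F7, and n-BuLi (THF, −78 °C) followed by protonation should give the silyl-protected alkyne tert-butyl(2-ethynyl-3,5-dimethoxy-6-prenylphenoxy)dimethylsilane F8. TBAF (THF, 0 °C) should return 10.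

Further compounds
F1 | step 10 | 1-[2,4-dimethoxy-6-(pivaloyloxy)-5-(3-methylbut-2-en-1-yl)phenyl]-2-[2,4-bis(pivaloyloxy)phenyl]ethan-1-one | COc1cc(OC)c(C(=O)Cc2ccc(OC(=O)C(C)(C)C)cc2OC(=O)C(C)(C)C)c(OC(=O)C(C)(C)C)c1CC=C(C)C
F2 | step 10 | 1-[2-hydroxy-4-methoxy-6-(pivaloyloxy)-5-(3-methylbut-2-en-1-yl)phenyl]-2-[2,4-bis(pivaloyloxy)phenyl]ethan-1-one | COc1cc(O)c(C(=O)Cc2ccc(OC(=O)C(C)(C)C)cc2OC(=O)C(C)(C)C)c(OC(=O)C(C)(C)C)c1CC=C(C)C
F3 | step 9 | (Z)-1-[2,4-dimethoxy-6-(pivaloyloxy)-5-(3-methylbut-2-en-1-yl)phenyl]-2-[2,4-bis(pivaloyloxy)phenyl]-1,2-bis(4,4,5,5-tetramethyl-1,3,2-dioxaborolan-2-yl)ethene | CC1(C)OB(OC1(C)C)/C(=C(\B1OC(C)(C)C(C)(C)O1)c1ccc(OC(=O)C(C)(C)C)cc1OC(=O)C(C)(C)C)c1c(OC)cc(OC)c(CC=C(C)C)c1OC(=O)C(C)(C)C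
F4 | step 9 | racemic 2-hydroxy-1-[2,4-dimethoxy-6-(pivaloyloxy)-5-(3-methylbut-2-en-1-yl)phenyl]-2-[2,4-bis(pivaloyloxy)phenyl]ethan-1-one | COc1cc(OC)c(C(=O)C(O)c2ccc(OC(=O)C(C)(C)C)cc2OC(=O)C(C)(C)C)c(OC(=O)C(C)(C)C)c1CC=C(C)C
F5 | step 9 | racemic 2-hydroxy-2-[2,4-dimethoxy-6-(pivaloyloxy)-5-(3-methylbut-2-en-1-yl)phenyl]-1-[2,4-bis(pivaloyloxy)phenyl]ethan-1-one | COc1cc(OC)c(C(O)C(=O)c2ccc(OC(=O)C(C)(C)C)cc2OC(=O)C(C)(C)C)c(OC(=O)C(C)(C)C)c1CC=C(C)C
F6 | step 5 | 2-[(tert-butyldimethylsilyl)oxy]-4,6-dimethoxy-3-(3-methylbut-2-en-1-yl)benzaldehyde | COc1cc(OC)c(C=O)c(O[Si](C)(C)C(C)(C)C)c1CC=C(C)C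
F7 | step 5 | tert-butyl[2-(2,2-dibromoethenyl)-3,5-dimethoxy-6-(3-methylbut-2-en-1-yl)phenoxy]dimethylsilane | COc1cc(OC)c(C=C(Br)Br)c(O[Si](C)(C)C(C)(C)C)c1CC=C(C)C
F8 | step 5 | tert-butyl[2-ethynyl-3,5-dimethoxy-6-(3-methylbut-2-en-1-yl)phenoxy]dimethylsilane | COc1cc(OC)c(C#C)c(O[Si](C)(C)C(C)(C)C)c1CC=C(C)C
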